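The numbers in the tables stem from a simulated flask on assumed constants; the scatter is artificial.

Saturday's run, with 1.00 equivalent of second substrate on the starting material, read a mean target of 51.0%. Friday's, with 4.00 equivalents, read 43.4%. The next flask is planned with 2.00 equivalents, the coupling partner and its feed left unchanged. The decision is whether that charge can stand.

the same everywhere: starting material 0.050 M

| flask | coupling partner | second substrate | protic impurity | remark | time |
|---|---|---|---|---|---|
| Saturday's | 0.065 M (fed, over 15 s) | 0.050 M | 1 mM | run made earlier |  |
| Friday's | 0.065 M (fed, over 15 s) | 0.20 M | 1 mM | run made earlier |  |
| flask | 0.0650 M (fed, over 15 s) | 0.100 M | 1.00 mM |  | 1.0 h |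

| Saturday's: time / min | Saturday's: target / % | Friday's: time / min | Friday's: target / % |
|---|---|---|---|
| 8.00 | 51.3 | 3.00 | 42.4 |
| 15.0 | 51.0 | 10.0 | 43.1 |
| 25.0 | 51.8 | 15.0 | 44.5 |
| 30.0 | 50.7 | 25.0 | 42.9 |
| 40.0 | 51.7 | 40.0 | 43.5 |
| 50.0 | 50.4 | 50.0 | 43.4 |
| 60.0 | 49.9 | 60.0 | 44.2 |

(each reading ± 0.5 percentage points)

1. why nothing more happens at 1.0 h, or that something still does (all of the starting material has reacted / it is still moving)
2. target at 1.0 h, in percent of the starting material charged

- the reaction counts as stopped when no species that holds the starting material changes by six tenths of a point or more over the second half of the time

Both runs read level from the first sample, so each mean serves as a final yield, and no rate constant is needed. Taken as a straight line, the two means give 2.5 percentage points. This is the price of an equivalent, the points of target lost per equivalent of second substrate charged, read from the two runs with the other charges and the feed held as they stood there. The planned flask stands one equivalent above Saturday's, so this reckoning gives 48.5%. Level readings point to a stopped flask, though neither run measured the starting material. The reckoned loss against Saturday's is one price, so the charge stands.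

The forecast, a little lower, reads: all of the starting material has reacted, target 48%, range 46% to 50%, and “the target is not being consumed afterwards”.

The flask gives 49.2%, and all of the starting material has reacted, with 0.23% of the starting material left at 1.00 h.

    coupling partner + protic impurity → quenched reagent (k = 13.0 M⁻¹ s⁻¹)
    starting material + coupling partner → target (k = 0.990 M⁻¹ s⁻¹)
    2 starting material → homo dimer (k = 0.630 M⁻¹ s⁻¹)
    second substrate + coupling partner → second product (k = 0.120 M⁻¹ s⁻¹)

The flask lands 0.70 points above the reckoning, less than one price. Its target stops near half of the charge because starting material pairs with itself: the same flask without that step gives 85.8%, and homo dimer holds 50.6% of the starting material charged at 1.00 h.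

A neighbouring flask with 0.025 M of second substrate, 0.500 equiv, stands half an equivalent below Saturday's, so the price gives 52.2%. That flask computes to 51.2%.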